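## Retrosynthetic overview

1. The target comes from a 1,2‑trans 1‑aryl‑tetralin‑2,3‑diester with oxygen at C4: O‑debenzylation, then acid removes the acetonides and the silyl group and eliminates the C4 oxygen to give C3=C4.
2. The C1–H bond comes from ionic hydrogenation of the oxygen bridge of a 1‑aryl‑1,4‑epoxytetralin (hydride axial, aryl trans to the C2 ester).
3. Key disconnection: the epoxytetralin is the Diels–Alder adduct of a 1‑aryl‑isobenzofuran, generated in the same flask from an acyclic hydroxy acetal, with the C2‑symmetric fumarate of benzyl‑protected (R)‑danshensu. The target's own ester groups act as the chiral auxiliaries.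
4. The hydroxy acetal comes from ortho‑lithiation of the acetal of acetonide‑protected 3,4‑dihydroxybenzaldehyde and addition to the same aldehyde; metalation between the acetal and the ring oxygen fixes the 7,8‑dioxygenation.
5. Ring order: furan ring of the isobenzofuran, then carbocycle plus oxygen bridge (same operation); bridge opened; dihydronaphthalene alkene last.

Assumption: natural (R)‑danshensu sodium salt is purchased; the π‑facial sense of the fumarate cycloaddition is taken by analogy to mandelate/lactate fumarates and must be confirmed on the cycloadduct.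

## Route

Step 1
Reactants: 1 sodium (2R)-3-(3,4-dihydroxyphenyl)-2-hydroxypropanoate (danshensu sodium salt)
Product: 2 benzyl (2R)-3-[3,4-bis(benzyloxy)phenyl]-2-hydroxypropanoate
Conditions: BnBr (3.3 equiv), K2CO3 (2.5 equiv), DMF, rt
Reagents that add atoms: benzyl bromide, BrCc1ccccc1
Why: Williamson O‑alkylation of the two phenoxides and the carboxylate; carbonate does not deprotonate the secondary alcohol, which stays free, and the stereocentre is untouched.

Step 2
Reactants: 2 benzyl (2R)-3-[3,4-bis(benzyloxy)phenyl]-2-hydroxypropanoate (2.05 equiv); 3 fumaryl chloride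
Product: 4 bis{(1R)-1-[3,4-bis(benzyloxy)benzyl]-2-(benzyloxy)-2-oxoethyl} (2E)-but-2-enedioate
Conditions: pyridine (2.5 equiv), DMAP (5 mol %), CH2Cl2, −10 °C → rt
Reagents that add atoms: none
Why: Double acylation of the alcohol by the acid chloride (nucleophilic acyl substitution) gives the C2‑symmetric fumarate with the E geometry and both (R) centres retained.

Step 3
Reactants: 5 3,4-dihydroxybenzaldehyde
Product: 6 2,2-dimethyl-1,3-benzodioxole-5-carbaldehyde
Conditions: 2,2-dimethoxypropane (3 equiv), TsOH (5 mol %), benzene, reflux through 4 Å MS; then brief 1 M HCl/THF wash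
Reagents that add atoms: 2,2-dimethoxypropane, COC(C)(C)OC
Why: Acid‑catalysed transketalisation protects the catechol as its acetonide with removal of MeOH; the acidic wash returns any aldehyde dimethyl acetal to the aldehyde.

Step 4
Reactants: 6 2,2-dimethyl-1,3-benzodioxole-5-carbaldehyde
Product: 7 5-(dimethoxymethyl)-2,2-dimethyl-1,3-benzodioxole
Conditions: HC(OMe)3 (3 equiv), PPTS (2 mol %), CH2Cl2, rt
Reagents that add atoms: trimethyl orthoformate, COC(OC)OC
Why: Acid‑catalysed acetalisation with the orthoformate masks the aldehyde as a base‑stable acetal that also serves as a directing group.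

Step 5
Reactants: 7 5-(dimethoxymethyl)-2,2-dimethyl-1,3-benzodioxole; 6 2,2-dimethyl-1,3-benzodioxole-5-carbaldehyde
Product: 8 [5-(dimethoxymethyl)-2,2-dimethyl-1,3-benzodioxol-4-yl](2,2-dimethyl-1,3-benzodioxol-5-yl)methanol (racemic)
Conditions: n-BuLi (1.1 equiv), THF, −20 → 0 °C; then 6, −78 °C → rt; H2O
Reagents that add atoms: none
Why: Directed ortho‑metalation occurs at the position flanked by the acetal and the dioxole oxygen (cooperative directing groups), and the aryllithium adds 1,2 to the aldehyde; the new carbinol centre is racemic and is erased in step 6.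

Step 6
Reactants: 8 [5-(dimethoxymethyl)-2,2-dimethyl-1,3-benzodioxol-4-yl](2,2-dimethyl-1,3-benzodioxol-5-yl)methanol; 4 bis{(1R)-1-[3,4-bis(benzyloxy)benzyl]-2-(benzyloxy)-2-oxoethyl} (2E)-but-2-enedioate (1.1 equiv)
Product: 11 oxa-bridged Diels–Alder adduct (1-aryl-1,4-epoxytetralin-2,3-diester), via cyclic methyl acetal 9 (not isolated), via isobenzofuran 10 (not isolated)
Conditions: AcOH (0.2 equiv), 4 Å MS, toluene, 80 °C, Ar
Reagents that add atoms: none
Why: Acid‑catalysed cyclisation of the hydroxy acetal and loss of MeOH generate the 1‑aryl‑isobenzofuran, which is trapped in a Diels–Alder reaction by the fumarate; the two (R)‑α‑acyloxy‑ester auxiliaries expose the same alkene face (anti to the arylmethyl groups in the s‑cis, C–H‑eclipsed conformer) and so set C2 and C3, while the bridgehead centres C1 and C4 (endo/exo orientation) do not matter because both are erased later.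

Step 7
Reactants: 11 oxa-bridged Diels–Alder adduct (1-aryl-1,4-epoxytetralin-2,3-diester)
Product: 12 1,2-trans-1-aryl-4-(triethylsilyloxy)tetralin-2,3-diester (benzyl- and acetonide-protected)
Conditions: Et3SiH (1.5 equiv), TESOTf (10 mol %), CH2Cl2, −78 → −40 °C; Et3N quench
Reagents that add atoms: triethylsilane, CC[SiH](CC)CC
Why: Silyl‑triflate‑catalysed ionic hydrogenation (reductive ether cleavage): the silylated bridge ionises at the doubly benzylic C1 and Et3SiH adds axially to the half‑chair cation with both esters pseudo‑equatorial (anti to the pseudo‑axial C2–H), which puts the aryl trans to the C2 ester (C1 = R) and leaves O4 as its silyl ether; the other orientation isomer of 11 gives only the C4 epimer, which converges in step 8.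

Step 8
Reactants: 12 1,2-trans-1-aryl-4-(triethylsilyloxy)tetralin-2,3-diester
Product: 14 CNP0244800.2 (target), via debenzylated silyl ether 13 (not isolated)
Conditions: H2 (1 atm), 10 % Pd/C, EtOAc–THF, rt; filter (Celite, Ar); TFA–H2O 9:1, 0 °C → rt; RP‑HPLC
Reagents that add atoms: none
Why: Hydrogenolytic O‑debenzylation is run while no alkene is present; after the catalyst is removed, acid hydrolyses the acetonides and the silyl ether and effects E1 dehydration of the para‑oxygen‑activated benzylic C4 position to the conjugated C3=C4 alkene, leaving C1, C2 and the danshensu centres untouched.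

## Compound list

1 | sodium (2R)-3-(3,4-dihydroxyphenyl)-2-hydroxypropanoate | [Na+].[O-]C(=O)[C@H](O)Cc1ccc(O)c(O)c1 | starting material
2 | benzyl (2R)-3-[3,4-bis(benzyloxy)phenyl]-2-hydroxypropanoate | O[C@H](Cc1ccc(OCc2ccccc2)c(OCc2ccccc2)c1)C(=O)OCc1ccccc1 | intermediate
3 | fumaryl chloride | ClC(=O)/C=C/C(=O)Cl | starting material
4 | bis{(1R)-1-[3,4-bis(benzyloxy)benzyl]-2-(benzyloxy)-2-oxoethyl} (2E)-but-2-enedioate | O=C(/C=C/C(=O)O[C@H](Cc1ccc(OCc2ccccc2)c(OCc2ccccc2)c1)C(=O)OCc1ccccc1)O[C@H](Cc1ccc(OCc2ccccc2)c(OCc2ccccc2)c1)C(=O)OCc1ccccc1 | intermediate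
5 | 3,4-dihydroxybenzaldehyde | O=Cc1ccc(O)c(O)c1 | starting material
6 | 2,2-dimethyl-1,3-benzodioxole-5-carbaldehyde | O=Cc1ccc2OC(C)(C)Oc2c1 | intermediate
7 | 5-(dimethoxymethyl)-2,2-dimethyl-1,3-benzodioxole | COC(OC)c1ccc2OC(C)(C)Oc2c1 | intermediate
8 | [5-(dimethoxymethyl)-2,2-dimethyl-1,3-benzodioxol-4-yl](2,2-dimethyl-1,3-benzodioxol-5-yl)methanol, racemic | COC(OC)c1ccc2OC(C)(C)Oc2c1C(O)c1ccc2OC(C)(C)Oc2c1 | intermediate
9 | cyclic methyl acetal: 3-aryl-1-methoxy-4,5-(isopropylidenedioxy)-1,3-dihydroisobenzofuran (aryl = 2,2-dimethyl-1,3-benzodioxol-5-yl), diastereomer mixture | COC1OC(c3ccc4OC(C)(C)Oc4c3)c2c3OC(C)(C)Oc3ccc12 | intermediate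
10 | 1-aryl-6,7-(isopropylidenedioxy)isobenzofuran | CC1(C)Oc2ccc(cc2O1)-c1occ2ccc3OC(C)(C)Oc3c12 | intermediate
11 | oxa-bridged adduct: 1-aryl-7,8-(isopropylidenedioxy)-1,4-epoxy-1,2,3,4-tetrahydronaphthalene-2,3-dicarboxylate, bis(benzyl-protected (R)-danshensu) ester; trans-diester, drawn with the C2 ester endo | O1[C@]2(c3ccc4OC(C)(C)Oc4c3)c3c4OC(C)(C)Oc4ccc3[C@H]1[C@H](C(=O)O[C@H](Cc5ccc(OCc6ccccc6)c(OCc6ccccc6)c5)C(=O)OCc5ccccc5)[C@H]2C(=O)O[C@H](Cc5ccc(OCc6ccccc6)c(OCc6ccccc6)c5)C(=O)OCc5ccccc5 | intermediate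
12 | (1R,2S,3R,4R)-1-aryl-7,8-(isopropylidenedioxy)-4-(triethylsilyloxy)tetralin-2,3-dicarboxylate, bis(benzyl-protected (R)-danshensu) ester | CC[Si](CC)(CC)O[C@H]1c2ccc3OC(C)(C)Oc3c2[C@@H](c2ccc3OC(C)(C)Oc3c2)[C@H](C(=O)O[C@H](Cc2ccc(OCc3ccccc3)c(OCc3ccccc3)c2)C(=O)OCc2ccccc2)[C@H]1C(=O)O[C@H](Cc1ccc(OCc2ccccc2)c(OCc2ccccc2)c1)C(=O)OCc1ccccc1 | intermediate
13 | debenzylated 12: bis[(R)-danshensu] ester with free catechols and acids, core still acetonide/silyl protected | CC[Si](CC)(CC)O[C@H]1c2ccc3OC(C)(C)Oc3c2[C@@H](c2ccc3OC(C)(C)Oc3c2)[C@H](C(=O)O[C@H](Cc2ccc(O)c(O)c2)C(=O)O)[C@H]1C(=O)O[C@H](Cc1ccc(O)c(O)c1)C(=O)O | intermediate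
14 | CNP0244800.2: (1R,2S)-1-(3,4-dihydroxyphenyl)-7,8-dihydroxy-1,2-dihydronaphthalene-2,3-dicarboxylic acid bis[(R)-1-carboxy-2-(3,4-dihydroxyphenyl)ethyl] ester | O=C(O[C@H](Cc1ccc(O)c(O)c1)C(=O)O)C1=Cc2ccc(O)c(O)c2[C@@H](c2ccc(O)c(O)c2)[C@@H]1C(=O)O[C@H](Cc1ccc(O)c(O)c1)C(=O)O | target

## Step count and risks

Total steps: 8. Longest linear sequence: 6 (5 → 6 → 7 → 8 → 11 → 12 → 14, steps 3–8); the danshensu branch (1 → 2 → 4) joins at step 6.

The three steps most likely to fail are steps 6, 7 and 5.

**Step 6.** The isobenzofuran is sensitive and the cycloaddition pairs a hindered diene with a hindered dienophile. The π‑facial control by the danshensu esters is an extrapolation from mandelate/lactate fumarates; its sense and magnitude are not secured, and nothing later in the route can correct the wrong face. The fallback gives up auxiliary control and resolves at the end. It sets out from 8 and rejoins the route at 14. Compound 8 is heated with maleic anhydride (cat. AcOH, toluene, 80 °C) to give the racemic oxa‑bridged anhydride F3. Reductive bridge opening as in step 7 (Et3SiH, cat. TESOTf) gives the silyloxy‑tetralin anhydride F4. TsOH in warm toluene eliminates silanol to the racemic trans‑1‑aryl‑1,2‑dihydronaphthalene anhydride F5. Opening of F5 with alcohol 2 (DMAP), then EDC/DMAP coupling of the remaining acid with a second equivalent of 2, gives the protected diester F6 and its (1S,2R) core diastereomer; C2 settles trans, and the two are separated by chromatography. BCl3/pentamethylbenzene (−78 °C) followed by TFA–H2O removes benzyl and acetonide groups without touching the alkene and gives 14.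

**Step 7.** The C1 cation can lose the C2 proton instead of accepting hydride, and the face of hydride delivery rests on a conformational argument. The fallback makes the elimination product on purpose and sets C1 by reduction under steric control. It sets out from 11 and rejoins at 12. TESOTf (1.2 equiv) with 2,6‑lutidine and no silane opens the bridge and gives the ring‑opened alkene F7 (C1=C2, O4 silylated). Conjugate reduction with nickel boride (NiCl2, NaBH4, low temperature) adds hydrogen to C1 from the face opposite the C3 ester and the C4 silyloxy group. If C2 comes out cis, brief DBU treatment equilibrates it to the trans ester, giving 12.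

**Step 5.** Lithiation of 7 may be incomplete or occur at the other position ortho to oxygen. The fallback replaces the acetal by an in situ directing group. It sets out from 6 and rejoins at 9. Aldehyde 6 is treated with lithium N,N,N′‑trimethylethylenediamide to give the lithium α‑amino alkoxide F1. F1 is lithiated between the two directing groups (n‑BuLi, THF, −20 °C) and quenched with more 6. Aqueous work‑up gives the lactol F2. MeOH/PPTS converts F2 into the cyclic methyl acetal 9, which is carried into the conditions of step 6.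

Further compounds
F1 | step 5 | lithium α-amino alkoxide of 6 (adduct with N,N,N′-trimethylethylenediamide) | [Li+].[O-]C(N(C)CCN(C)C)c1ccc2OC(C)(C)Oc2c1
F2 | step 5 | lactol: 3-aryl-4,5-(isopropylidenedioxy)-1,3-dihydroisobenzofuran-1-ol (aryl = 2,2-dimethyl-1,3-benzodioxol-5-yl), racemic diastereomer mixture | OC1OC(c3ccc4OC(C)(C)Oc4c3)c2c3OC(C)(C)Oc3ccc12
F3 | step 6 | oxa-bridged maleic anhydride adduct of 10, racemic, exo isomer drawn | O1[C@]2(c3ccc4OC(C)(C)Oc4c3)c3c4OC(C)(C)Oc4ccc3[C@H]1[C@@H]5C(=O)OC(=O)[C@H]25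
F4 | step 6 | 1-aryl-7,8-(isopropylidenedioxy)-4-(triethylsilyloxy)tetralin-2,3-dicarboxylic anhydride, racemic diastereomer mixture | CC[Si](CC)(CC)OC1c2ccc3OC(C)(C)Oc3c2C(c2ccc3OC(C)(C)Oc3c2)C2C(=O)OC(=O)C12
F5 | step 6 | trans-1-aryl-7,8-(isopropylidenedioxy)-1,2-dihydronaphthalene-2,3-dicarboxylic anhydride, racemic, one enantiomer drawn | O=C1OC(=O)C2=Cc3ccc4OC(C)(C)Oc4c3[C@@H](c3ccc4OC(C)(C)Oc4c3)[C@H]12
F6 | step 6 | (1R,2S)-1-aryl-7,8-(isopropylidenedioxy)-1,2-dihydronaphthalene-2,3-dicarboxylate, bis(benzyl-protected (R)-danshensu) ester | O=C(O[C@H](Cc1ccc(OCc2ccccc2)c(OCc2ccccc2)c1)C(=O)OCc1ccccc1)C1=Cc2ccc3OC(C)(C)Oc3c2[C@@H](c2ccc3OC(C)(C)Oc3c2)[C@@H]1C(=O)O[C@H](Cc1ccc(OCc2ccccc2)c(OCc2ccccc2)c1)C(=O)OCc1ccccc1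
F7 | step 7 | ring-opened alkene: 1-aryl-7,8-(isopropylidenedioxy)-4-(triethylsilyloxy)-3,4-dihydronaphthalene-2,3-dicarboxylate, bis(benzyl-protected (R)-danshensu) ester | CC[Si](CC)(CC)O[C@H]1c2ccc3OC(C)(C)Oc3c2C(c2ccc3OC(C)(C)Oc3c2)=C(C(=O)O[C@H](Cc2ccc(OCc3ccccc3)c(OCc3ccccc3)c2)C(=O)OCc2ccccc2)[C@H]1C(=O)O[C@H](Cc1ccc(OCc2ccccc2)c(OCc2ccccc2)c1)C(=O)OCc1ccccc1
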